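The readings stem from a simulated flask on assumed constants.

The vessel was closed and stirred. It held a racemate of the two substrates, partner, a racemization catalyst and a single-handed free catalyst. Two runs differed in free catalyst loading.

| flask | left-handed substrate | right-handed substrate | partner | free catalyst | racemization catalyst | remark | time |
|---|---|---|---|---|---|---|---|
| delta | 0.25 M | 0.25 M | 4 equiv | 0.05 mol% | 5 mol% | the very flask that is asked about, followed so far |  |
| zeta | 0.25 M | 0.25 M | 4 equiv | 0.034 mol% | 5 mol% | run made earlier |  |
| flask | 0.25 M | 0.25 M | 4.00 equiv | 0.05 mol% | 5 mol% |  | 40 h |

- delta (time / h: left-handed product / %, right-handed substrate / %, left-handed substrate / %): 1.50: 49.8, 24.8, 21.5; 3.00: 55.5, 22.0, 20.3; 5.00: 55.2, 21.5, 20.7; 6.00: 55.1, 21.2, 20.2; 8.00: 54.7, 21.8, 20.9; 10.0: 55.3, 21.4, 20.2; 12.0: 54.8, 20.9, 21.1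
- zeta (time / h: left-handed product / %, right-handed substrate / %, left-handed substrate / %): 3.00: 43.4, 25.7, 26.4; 5.00: 43.9, 26.2, 25.4; 8.00: 44.1, 25.8, 25.8; 12.0: 43.9, 26.2, 26.5; 15.0: 44.3, 25.7, 25.8; 25.0: 44.9, 26.4, 26.3; 40.0: 45.0, 26.3, 27.3

(readings scatter by 0.5 percentage points)

- free catalyst is single-handed; left-handed substrate and right-handed substrate are mirror images of each other, charged as a racemate, each of them at the stated concentration
- the reaction counts as stopped when no species that holds the left-handed substrate and right-handed substrate together changes by six tenths of a point or more over the second half of the time

- at 40 h, what has stopped the reaction, if anything has (forward and back rates have come level / it is still moving / all of the left-handed substrate has reacted / the partner has run out first / no working catalyst is left)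
- how much left-handed product there is at 40 h, in percent of the left-handed substrate and right-handed substrate together charged
- how much right-handed substrate there is at 40 h, in percent of the left-handed substrate and right-handed substrate together charged

I averaged the flat stretches. The delta run, from 3.00 h, kept 42.0% of both substrates together. The zeta run, from 3.00 h, kept 52.3%. I called the natural logarithm of charged over remaining substrate the reach: 0.867 for delta, 0.649 for zeta.

The asked flask is the delta run, so its plateau was my first way to the remainder. My second way scaled the zeta reach by loading, as a catalyst dying first-order at a fixed pace requires. That gave 38.5%, which is 3.5 percentage points below the plateau, with each reading good to 0.5 points.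

So I suspected the proportion. I assumed instead that partner decays first-order while product also consumes it. The reach should then follow loading times the partner not turned into product. I defined the reach constant as reach divided by loading and by those equivalents: 610 for delta and 627 for zeta. Their ratio, 1.03, stood closer to one than the ratio of reach per loading, 1.10. The proportion was the way that cheated. I committed to the plateau, 21.0% of right-handed substrate, and to lost partner as the stop, though no reading showed partner.

The forecast gave 55.2% of left-handed product, 21% of right-handed substrate, and this end: no working catalyst is left. Its ground: “This leaves the free catalyst dying, with the yield set by its loading.”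

The flask gave 54.7% of left-handed product, 20.9% of right-handed substrate, and this end: the partner has run out first.

    partner + free catalyst + left-handed substrate → free catalyst + left-handed product (k = 350 M⁻² min⁻¹)
    partner + free catalyst + right-handed substrate → free catalyst + right-handed product (k = 21.0 M⁻² min⁻¹)
    left-handed substrate + racemization catalyst ⇌ right-handed substrate + racemization catalyst, rate k3*[racemization catalyst]*[left-handed substrate] forward; the back reaction follows from the equilibrium constant (k = 110 M⁻¹ min⁻¹)
    partner → decomposition product (k = 1.40 × 10⁻⁴ min⁻¹)
    partner → decomposed reagent (k = 0.0180 min⁻¹)
    2 racemization catalyst → spent catalyst (k = 22.0 M⁻¹ min⁻¹)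

At 40.0 h partner stood at 0% of its charge, less than the 42% of its charge still there of right-handed substrate, while free catalyst stood at 100%. A neighbour flask with 1.00 equiv of partner made 17.2% of left-handed product and 1.05% of right-handed product. Those amounts and the reach constant of 610 gave 41.2% of right-handed substrate. That neighbour flask held 40.9%.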